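**Retrosynthetic overview**

1. The C15 acid comes from its methyl ester, the C19 angelate from the C19 alcohol, and the (13Z)-enoate from syn-carbocupration of an alkynoate grown from a terminal alkyne that is carried from the start.
2. The C4 quaternary centre (C18 methyl, axial C19) comes from the C4 ketone of a trans-decalone by one-carbon Wittig homologation and α-face methylation of the aldehyde enolate.
3. Ring B is disconnected at C5–C6 and C7=C8: C5 is the α-carbon of the C4 ketone (fluoride-freed enolate of a silyl enol ether), C8 is a methyl ketone on C9, and C6–C7 is vinyltriphenylphosphonium bromide (conjugate addition, then intramolecular Wittig).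
4. The C9–C10 bond and both stereocentres come from an Ireland–Claisen rearrangement of the hex-5-ynoate of (R)-3-methylcyclohex-2-en-1-ol; the transposed C4=C5 alkene is then turned into the C4 ketone and its C5 enol ether. Ring A is present from the first step; ring B is closed in the key step.
5. Enabling feature: the only double bond of ring B is the trisubstituted C7=C8, whose C8 carries the C17 methyl and so maps onto a methyl ketone; the ring-fusion carbon C5 sits next to C4, which can be held as a ketone until ring B is closed; the remaining ring B atoms C6–C7 are exactly a vinylphosphonium unit.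

Key step: step 7

Remark: locants C1–C20 are those of the labdane skeleton (ring A = C1–C5 and C10; ring B = C5–C10; C11–C16 side chain on C9; C17 on C8; C18 and C19 on C4; C20 on C10).

**Route**

Step 1
Reactants: 1 3-methylcyclohex-2-en-1-one
Product: 2 (1R)-3-methylcyclohex-2-en-1-ol
Conditions: (S)-1-methyl-3,3-diphenyltetrahydro-1H,3H-pyrrolo[1,2-c][1,3,2]oxazaborole (10 mol %), catecholborane, toluene, −78 °C; then MeOH, aq. NaOH
Reagents that add atoms: none
Why: Corey–Bakshi–Shibata reduction, in which the oxazaborolidine–borane complex binds the ketone with the alkenyl carbon as the large group and delivers hydride to one face, should give the (R)-alcohol whose C4–O stereocentre is the source of all later absolute configuration (the antipodal catalyst is at hand should the sense be reversed).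

Step 2
Reactants: 2 (1R)-3-methylcyclohex-2-en-1-ol; 3 hex-5-ynoic acid
Product: 4 (1R)-3-methylcyclohex-2-en-1-yl hex-5-ynoate
Conditions: N,N'-dicyclohexylcarbodiimide, 4-(dimethylamino)pyridine (cat.), CH2Cl2, 0 °C → rt
Reagents that add atoms: none
Why: Steglich esterification (carbodiimide activation with nucleophilic acyl transfer) joins ring A to the C8–C14 chain without touching the carbinol stereocentre.

Step 3
Reactants: 4 (1R)-3-methylcyclohex-2-en-1-yl hex-5-ynoate
Product: 7 (2R)-2-[(1S)-1-methylcyclohex-2-en-1-yl]hex-5-ynoic acid, via silyl ketene acetal 5 (not isolated), via trimethylsilyl ester 6 (not isolated)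
Conditions: LiN(i-Pr)2 (2.3 equiv), THF/DMPU, −78 °C; Me3SiCl (3 equiv), −78 °C → 45 °C; then K2CO3 (cat.), MeOH/H2O; aq. citric acid
Reagents that add atoms: none
Why: Ireland–Claisen rearrangement, in which the ester enolate formed in the DMPU medium is silylated to the (Z)-ketene acetal (chain cis to OSiMe3, the alkyne being C-silylated by the second equivalent of base) and the suprafacial [3,3] shift through the boat-like transition state usual for cyclohex-2-enyl esters forms the C9–C10 bond on the face of the departing C4–O bond, so that the C4 chirality is transferred to the quaternary C10 and the ketene acetal geometry sets C9.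

Step 4
Reactants: 7 (2R)-2-[(1S)-1-methylcyclohex-2-en-1-yl]hex-5-ynoic acid
Product: 8 (3R)-3-[(1S)-1-methylcyclohex-2-en-1-yl]hept-6-yn-2-one
Conditions: MeLi (3.5 equiv), Et2O, 0 °C → rt; inverse quench into cold 1 M HCl
Reagents that add atoms: methyllithium, [Li]C
Why: Addition of methyllithium to the lithium carboxylate stops at the geminal dialkoxide, which collapses to the methyl ketone (C8 with the C17 methyl) only on the acidic quench, so that over-addition and epimerisation of C9 are not expected while the alkyne is carried as its acetylide.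

Step 5
Reactants: 8 (3R)-3-[(1S)-1-methylcyclohex-2-en-1-yl]hept-6-yn-2-one
Product: 10 (3R)-2-bromo-3-methyl-3-[(3R)-2-oxohept-6-yn-3-yl]cyclohexan-1-one (C2 epimers), via bromohydrin 9 (not isolated)
Conditions: N-bromosuccinimide (1.1 equiv), 2-iodoxybenzoic acid (2 equiv), DMSO/H2O, rt
Reagents that add atoms: N-bromosuccinimide, O=C1CCC(=O)N1Br; water, O
Why: Bromohydrin formation with in-flask alcohol oxidation, in which the bromonium ion of the C4=C5 alkene is opened by the oxygen nucleophile at C4 (the carbon remote from the quaternary C10, attack at the neopentyl-type C5 being disfavoured) and 2-iodoxybenzoic acid oxidises the C4 alcohol, leaves the halogen on C5 next to the new C4 ketone, the two transient stereocentres being of no consequence.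

Step 6
Reactants: 10 (3R)-2-bromo-3-methyl-3-[(3R)-2-oxohept-6-yn-3-yl]cyclohexan-1-one
Product: 11 (3R)-3-{(1S)-1-methyl-3-[(trimethylsilyl)oxy]cyclohex-2-en-1-yl}hept-6-yn-2-one
Conditions: Zn dust, Me3SiCl, TMEDA, Et2O, 0 °C → rt
Reagents that add atoms: chlorotrimethylsilane, C[Si](C)(C)Cl
Why: Reductive silylation of an α-bromo ketone, in which zinc inserts into the C5–Br bond and the zinc enolate is trapped on oxygen, fixes the enol double bond between C4 and C5 regiospecifically and leaves the methyl ketone free.

Step 7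
Reactants: 11 (3R)-3-{(1S)-1-methyl-3-[(trimethylsilyl)oxy]cyclohex-2-en-1-yl}hept-6-yn-2-one; 12 ethenyl(triphenyl)phosphonium bromide
Product: 15 (4aR,5S,8aR)-5-(but-3-yn-1-yl)-4a,6-dimethyl-3,4,4a,5,8,8a-hexahydronaphthalen-1(2H)-one, via sulfonium enolate 13 (not isolated), via phosphonium ylide 14 (not isolated)
Conditions: (Me2N)3S+ Me3SiF2− (TASF, 1.05 equiv), 12 (1.5 equiv), THF/DMF, −60 °C → rt, then 50 °C
Reagents that add atoms: none
Why: Fluoride from TASF cleaves the O–Si bond of 11 and frees the C5 enolate regiospecifically; this enolate adds through C5 to the β-carbon of 12 (bond C5–C6) to give the non-stabilised ylide 14, whose carbon C7 attacks the C8 methyl ketone in an intramolecular Wittig olefination that forms C7=C8 without positional isomers. The closest known reaction type is the annulation of ketone-bearing enolates with vinylphosphonium salts (conjugate addition, then intramolecular Wittig reaction), combined with fluoride-mediated regiospecific enolate generation from silyl enol ethers. Ring B closes in the 6-exo mode by addition of the ylide carbon to the carbonyl and collapse of the oxaphosphetane; attack on the C4 carbonyl would need a four-membered ring and is not expected. The new stereocentre C5 is set in the conjugate addition, the acceptor approaching the enolate face opposite to the large C9 substituent on the quaternary C10, which after ring flip gives the trans ring fusion (5α-H, 10β-methyl). The step needs C- over O-alkylation, no proton transfer from the methyl ketone to the enolate before C–C bond formation, and no epimerisation of C9; the soft cationic acceptor in excess, the aprotic medium at low temperature and the low basicity of the ylide toward ketone α-hydrogens are relied on for this.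

Step 8
Reactants: 15 (4aR,5S,8aR)-5-(but-3-yn-1-yl)-4a,6-dimethyl-3,4,4a,5,8,8a-hexahydronaphthalen-1(2H)-one
Product: 17 5-(but-3-yn-1-yl)-4a,6-dimethyl-1,2,3,4,4a,5,8,8a-octahydronaphthalene-1-carbaldehyde (ring stereocentres as in 15; C4 epimers), via methyl enol ether 16 (not isolated)
Conditions: Ph3P(CH2OMe)Cl, KN(SiMe3)2, THF, 0 °C → rt; then 2 M HCl, THF, rt
Reagents that add atoms: (methoxymethyl)triphenylphosphonium chloride, COC[P+](c1ccccc1)(c1ccccc1)c1ccccc1.[Cl-]; water, O
Why: Wittig methoxymethylenation of the C4 ketone and acid hydrolysis of the enol ether (one-carbon homologation) introduce C19 as an aldehyde, the ylide being kept in excess over free base to limit enolisation toward C5 and the C4 configuration being left open because it is set in step 9.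

Step 9
Reactants: 17 5-(but-3-yn-1-yl)-4a,6-dimethyl-1,2,3,4,4a,5,8,8a-octahydronaphthalene-1-carbaldehyde
Product: 18 (1S,4aR,5S,8aR)-5-(but-3-yn-1-yl)-1,4a,6-trimethyl-1,2,3,4,4a,5,8,8a-octahydronaphthalene-1-carbaldehyde
Conditions: KOt-Bu (1.1 equiv), THF, −40 °C; MeI, −40 → 0 °C
Reagents that add atoms: iodomethane, CI
Why: In this alkylation of the exocyclic aldehyde enolate, iodomethane approaches C4 from the equatorial α-face because the axial β-face is blocked by the 1,3-diaxial C10 methyl group, so that the new methyl becomes C18 and the formyl group C19 is left axial, while one equivalent of base leaves the much less acidic alkyne C–H alone.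

Step 10
Reactants: 18 (1S,4aR,5S,8aR)-5-(but-3-yn-1-yl)-1,4a,6-trimethyl-1,2,3,4,4a,5,8,8a-octahydronaphthalene-1-carbaldehyde
Product: 19 [(1S,4aR,5S,8aR)-5-(but-3-yn-1-yl)-1,4a,6-trimethyl-1,2,3,4,4a,5,8,8a-octahydronaphthalen-1-yl]methanol
Conditions: NaBH4, MeOH, 0 °C
Reagents that add atoms: none
Why: Hydride reduction of the neopentyl aldehyde gives the C19 alcohol without touching any stereocentre.

Step 11
Reactants: 19 [(1S,4aR,5S,8aR)-5-(but-3-yn-1-yl)-1,4a,6-trimethyl-1,2,3,4,4a,5,8,8a-octahydronaphthalen-1-yl]methanol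
Product: 20 methyl (4S,5R,9S,10R)-19-hydroxy-16-norlabd-7-en-13-yn-15-oate
Conditions: PdCl2 (5 mol %), CuCl2 (2.2 equiv), NaOAc (2.2 equiv), CO (1 atm), MeOH, rt
Reagents that add atoms: carbon monoxide, [C-]#[O+]; methanol, CO
Why: Oxidative alkoxycarbonylation of the terminal alkyne, in which the alkynyl complex of divalent palladium inserts CO and is cleaved by methanol while CuCl2 returns zerovalent palladium to the divalent state, installs C15 as the alk-2-ynoate, the isolated trisubstituted alkene and the alcohol not being expected to react at room temperature.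

Step 12
Reactants: 20 methyl (4S,5R,9S,10R)-19-hydroxy-16-norlabd-7-en-13-yn-15-oate
Product: 21 methyl (4S,5R,9S,10R,13Z)-19-hydroxylabda-7,13-dien-15-oate
Conditions: Me2CuLi (from CuI and MeLi, 3 equiv), THF, −78 °C; MeOH then aq. NH4Cl at −78 °C
Reagents that add atoms: lithium dimethylcuprate (Me2CuLi), [Li+].C[Cu-]C
Why: In this conjugate syn-carbocupration of the alkynoate, methyl (C16) and copper add to the same side of the triple bond and the alkenylcopper is protonated with retention when quenched cold, which places C12 cis to the ester ((13Z) geometry), the extra cuprate being consumed by the free hydroxyl.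

Step 13
Reactants: 21 methyl (4S,5R,9S,10R,13Z)-19-hydroxylabda-7,13-dien-15-oate; 22 (2Z)-2-methylbut-2-enoic acid (angelic acid)
Product: 24 methyl (4S,5R,9S,10R,13Z)-19-{[(2Z)-2-methylbut-2-enoyl]oxy}labda-7,13-dien-15-oate, via mixed anhydride 23 (not isolated)
Conditions: 22, 2,4,6-trichlorobenzoyl chloride, Et3N, toluene, rt; then 21, toluene, 80 °C
Reagents that add atoms: none
Why: In this Yamaguchi esterification the mixed anhydride is attacked by the neopentyl C19 alcohol at the less hindered angeloyl carbonyl, and in the absence of a nucleophilic catalyst the (Z) geometry of the angelate is expected to be kept.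

Step 14
Reactants: 24 methyl (4S,5R,9S,10R,13Z)-19-{[(2Z)-2-methylbut-2-enoyl]oxy}labda-7,13-dien-15-oate
Product: 25 (4S,5R,9S,10R,13Z)-19-{[(2Z)-2-methylbut-2-enoyl]oxy}labda-7,13-dien-15-oic acid (CNP0249147.1, the target)
Conditions: Me3SnOH, 1,2-dichloroethane, 70 °C; then 0.1 M HCl
Reagents that add atoms: trimethyltin hydroxide, C[Sn](C)(C)O
Why: In this tin hydroxide-mediated ester cleavage Me3SnOH attacks the methyl ester at the acyl carbon under neutral conditions, whereas the angelate on the neopentyl C19 oxygen next to the quaternary C4 is much more hindered and should survive, and neither (Z) double bond is isomerised.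

**Compound list**

1 | 3-methylcyclohex-2-en-1-one | CC1=CC(=O)CCC1 | starting material
2 | (1R)-3-methylcyclohex-2-en-1-ol | O[C@H]1C=C(C)CCC1 | intermediate
3 | hex-5-ynoic acid | C#CCCCC(=O)O | starting material
4 | (1R)-3-methylcyclohex-2-en-1-yl hex-5-ynoate | C#CCCCC(=O)O[C@H]1C=C(C)CCC1 | intermediate
5 | trimethyl({(1Z)-1-{[(1R)-3-methylcyclohex-2-en-1-yl]oxy}-6-(trimethylsilyl)hex-1-en-5-yn-1-yl}oxy)silane (silyl ketene acetal, chain cis to OSiMe3) | C[Si](C)(C)C#CCC/C=C(\O[Si](C)(C)C)O[C@H]1C=C(C)CCC1 | intermediate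
6 | trimethylsilyl (2R)-2-[(1S)-1-methylcyclohex-2-en-1-yl]-6-(trimethylsilyl)hex-5-ynoate | C[Si](C)(C)OC(=O)[C@H](CCC#C[Si](C)(C)C)[C@@]1(C)CCCC=C1 | intermediate
7 | (2R)-2-[(1S)-1-methylcyclohex-2-en-1-yl]hex-5-ynoic acid | OC(=O)[C@H](CCC#C)[C@@]1(C)CCCC=C1 | intermediate
8 | (3R)-3-[(1S)-1-methylcyclohex-2-en-1-yl]hept-6-yn-2-one | CC(=O)[C@H](CCC#C)[C@@]1(C)CCCC=C1 | intermediate
9 | (3R)-3-[(1R)-2-bromo-3-hydroxy-1-methylcyclohexyl]hept-6-yn-2-one (trans-bromohydrin, ring C2 and C3 not defined) | CC(=O)[C@H](CCC#C)[C@@]1(C)CCCC(O)C1Br | intermediate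
10 | (3R)-2-bromo-3-methyl-3-[(3R)-2-oxohept-6-yn-3-yl]cyclohexan-1-one (C2 epimers) | CC(=O)[C@H](CCC#C)[C@@]1(C)CCCC(=O)C1Br | intermediate
11 | (3R)-3-{(1S)-1-methyl-3-[(trimethylsilyl)oxy]cyclohex-2-en-1-yl}hept-6-yn-2-one | CC(=O)[C@H](CCC#C)[C@@]1(C)CCCC(O[Si](C)(C)C)=C1 | intermediate
12 | ethenyl(triphenyl)phosphonium bromide (vinyltriphenylphosphonium bromide) | C=C[P+](c1ccccc1)(c1ccccc1)c1ccccc1.[Br-] | starting material
13 | tris(dimethylamino)sulfonium (3S)-3-methyl-3-[(3R)-2-oxohept-6-yn-3-yl]cyclohex-1-en-1-olate | CC(=O)[C@H](CCC#C)[C@@]1(C)CCCC([O-])=C1.CN(C)[S+](N(C)C)N(C)C | intermediate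
14 | 3-methyl-3-[(3R)-2-oxohept-6-yn-3-yl]-2-[2-(triphenyl-λ5-phosphanylidene)ethyl]cyclohexan-1-one (C2 chain trans to the oxoheptynyl group, C3 as in 11) | CC(=O)[C@H](CCC#C)[C@@]1(C)CCCC(=O)[C@@H]1CC=P(c1ccccc1)(c1ccccc1)c1ccccc1 | intermediate
15 | (4aR,5S,8aR)-5-(but-3-yn-1-yl)-4a,6-dimethyl-3,4,4a,5,8,8a-hexahydronaphthalen-1(2H)-one (trans-fused; 15,16,18,19-tetranorlabd-7-en-13-yn-4-one) | O=C1CCC[C@]2(C)[C@@H](CCC#C)C(C)=CC[C@@H]12 | intermediate
16 | 5-(but-3-yn-1-yl)-1-(methoxymethylidene)-4a,6-dimethyl-1,2,3,4,4a,5,8,8a-octahydronaphthalene (ring stereocentres as in 15, E/Z mixture) | COC=C1CCC[C@]2(C)[C@@H](CCC#C)C(C)=CC[C@@H]12 | intermediate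
17 | 5-(but-3-yn-1-yl)-4a,6-dimethyl-1,2,3,4,4a,5,8,8a-octahydronaphthalene-1-carbaldehyde (ring stereocentres as in 15, C4 epimers) | O=CC1CCC[C@]2(C)[C@@H](CCC#C)C(C)=CC[C@@H]12 | intermediate
18 | (1S,4aR,5S,8aR)-5-(but-3-yn-1-yl)-1,4a,6-trimethyl-1,2,3,4,4a,5,8,8a-octahydronaphthalene-1-carbaldehyde (15,16-dinorlabd-7-en-13-yn-19-al) | O=C[C@@]1(C)CCC[C@]2(C)[C@@H](CCC#C)C(C)=CC[C@@H]12 | intermediate
19 | [(1S,4aR,5S,8aR)-5-(but-3-yn-1-yl)-1,4a,6-trimethyl-1,2,3,4,4a,5,8,8a-octahydronaphthalen-1-yl]methanol (15,16-dinorlabd-7-en-13-yn-19-ol) | OC[C@@]1(C)CCC[C@]2(C)[C@@H](CCC#C)C(C)=CC[C@@H]12 | intermediate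
20 | methyl (4S,5R,9S,10R)-19-hydroxy-16-norlabd-7-en-13-yn-15-oate | OC[C@@]1(C)CCC[C@]2(C)[C@@H](CCC#CC(=O)OC)C(C)=CC[C@@H]12 | intermediate
21 | methyl (4S,5R,9S,10R,13Z)-19-hydroxylabda-7,13-dien-15-oate | OC[C@@]1(C)CCC[C@]2(C)[C@@H](CC/C(C)=C\C(=O)OC)C(C)=CC[C@@H]12 | intermediate
22 | (2Z)-2-methylbut-2-enoic acid (angelic acid) | C/C=C(/C)C(=O)O | starting material
23 | (2Z)-2-methylbut-2-enoic 2,4,6-trichlorobenzoic anhydride | C/C=C(/C)C(=O)OC(=O)c1c(Cl)cc(Cl)cc1Cl | intermediate
24 | methyl (4S,5R,9S,10R,13Z)-19-{[(2Z)-2-methylbut-2-enoyl]oxy}labda-7,13-dien-15-oate | C/C=C(/C)C(=O)OC[C@@]1(C)CCC[C@]2(C)[C@@H](CC/C(C)=C\C(=O)OC)C(C)=CC[C@@H]12 | intermediate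
25 | (4S,5R,9S,10R,13Z)-19-{[(2Z)-2-methylbut-2-enoyl]oxy}labda-7,13-dien-15-oic acid (CNP0249147.1) | C/C=C(/C)C(=O)OC[C@@]1(C)CCC[C@]2(C)[C@@H](CC/C(C)=C\C(=O)O)C(C)=CC[C@@H]12 | target

**Step count and risks**

Total step count: 14. Longest linear sequence: 14 steps (1 → 25); compounds 3, 12 and 22 are purchased.

Steps most likely to fail:

Step 7. The fluoride-freed enolate may take a proton from the methyl ketone before it finds the acceptor (loss of regiocontrol, aldol closure), it may react on oxygen, or the acceptor may approach C5 from the face of the C9 substituent. The fallback makes the two bonds separately and without an enolate. It sets out from bromo ketone 10, which is allylated at C5 under radical chain conditions (allyltributylstannane, 2,2'-azobis(2-methylpropanenitrile), benzene, 80 °C; Keck allylation) to give 3-methyl-3-[(3R)-2-oxohept-6-yn-3-yl]-2-(prop-2-en-1-yl)cyclohexan-1-one F1, in which C5 can still be equilibrated. Lemieux–Johnson cleavage of the terminal alkene (OsO4 cat., NaIO4, 2,6-lutidine, dioxane/H2O) gives {2-methyl-6-oxo-2-[(3R)-2-oxohept-6-yn-3-yl]cyclohexyl}acetaldehyde F2. Intramolecular McMurry coupling of the C7 aldehyde with the C8 ketone (TiCl3, Zn–Cu couple, DME, high dilution, reflux; the C4 ketone cannot close a ring with C7) should then form C7=C8, and the route is rejoined at 15.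

Step 5. The bromonium ion may be opened at the wrong carbon, or by the C8 carbonyl oxygen instead of the solvent, or the product may be over-oxidised. The fallback rests on the steric difference between two hydroxyl groups and not on the regiochemistry of ring opening. It sets out from 8, which is dihydroxylated (OsO4 cat., N-methylmorpholine N-oxide, acetone/H2O) to 3-(2,3-dihydroxy-1-methylcyclohexyl)hept-6-yn-2-one F3 (cis-diol). The less hindered C4 hydroxyl is oxidised (2,2,6,6-tetramethylpiperidin-1-oxyl cat., PhI(OAc)2, CH2Cl2) to 2-hydroxy-3-methyl-3-[(3R)-2-oxohept-6-yn-3-yl]cyclohexan-1-one F4, and acetylation (Ac2O, 4-(dimethylamino)pyridine) gives 2-methyl-6-oxo-2-[(3R)-2-oxohept-6-yn-3-yl]cyclohexyl acetate F5. Reductive cleavage of the C5–O bond with SmI2 (THF, −78 °C) and silylation of the samarium enolate on oxygen with Me3SiCl returns to the route at 11.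

Step 9. The hindered aldehyde enolate may be methylated on oxygen, or iodomethane may enter from the β-face. The fallback brings in the C18 methyl by carbenoid addition instead of enolate alkylation. It sets out from enol ether 16, isolated instead of being hydrolysed in step 8. Simmons–Smith cyclopropanation of the electron-rich exocyclic double bond from the α-face (Et2Zn, CH2I2, CH2Cl2, 0 °C) gives the spiro methoxycyclopropane F6 (cyclopropane CH2 on the α-face of C4). Acid-mediated opening of the alkoxycyclopropane (aq. HCl, THF) turns the ring CH2 into the C18 methyl and C19 into the formyl group, and the route is rejoined at 18.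

**Further compounds**

F1 | step 7 | 3-methyl-3-[(3R)-2-oxohept-6-yn-3-yl]-2-(prop-2-en-1-yl)cyclohexan-1-one (allyl trans to the oxoheptynyl group) | CC(=O)[C@H](CCC#C)[C@@]1(C)CCCC(=O)[C@@H]1CC=C
F2 | step 7 | {2-methyl-6-oxo-2-[(3R)-2-oxohept-6-yn-3-yl]cyclohexyl}acetaldehyde (same relative configuration as F1) | CC(=O)[C@H](CCC#C)[C@@]1(C)CCCC(=O)[C@@H]1CC=O
F3 | step 5 | 3-(2,3-dihydroxy-1-methylcyclohexyl)hept-6-yn-2-one (cis-diol, C9 and C10 as in 8) | CC(=O)[C@H](CCC#C)[C@@]1(C)CCCC(O)C1O
F4 | step 5 | 2-hydroxy-3-methyl-3-[(3R)-2-oxohept-6-yn-3-yl]cyclohexan-1-one | CC(=O)[C@H](CCC#C)[C@@]1(C)CCCC(=O)C1O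
F5 | step 5 | 2-methyl-6-oxo-2-[(3R)-2-oxohept-6-yn-3-yl]cyclohexyl acetate | CC(=O)[C@H](CCC#C)[C@@]1(C)CCCC(=O)C1OC(C)=O
F6 | step 9 | spiro methoxycyclopropane of 16 at C4 (cyclopropane CH2 on the α-face, ring stereocentres as in 15) | COC1C[C@@]12CCC[C@]3(C)[C@@H](CCC#C)C(C)=CC[C@@H]23
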